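The decade per hour is my unit here: one decade is one power of ten lost by a difference. The single-handed free catalyst takes left-handed substrate first, yet the product of both runs ends racemic.

| flask | left-handed substrate | right-handed substrate | reagent | free catalyst | remark | time |
|---|---|---|---|---|---|---|
| green | 1.5 M | 1.5 M | 1.2 equiv | 4.5 mol% | run made earlier |  |
| red | 1.5 M | 1.5 M | 1.2 equiv | 10 mol% | run made earlier |  |
| flask | 1.5 M | 1.5 M | 1.20 equiv | 6.7 mol% |  | 6.0 h |

| run | time / h | left-handed product / % | right-handed product / % | left-handed substrate / % |
|---|---|---|---|---|
| green | 1.00 | 27 | 21 | 10 |
| green | 2.00 | 30 | 26 | 4 |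
| green | 3.00 | 26 | 26 | 0 |
| green | 4.00 | 26 | 30 | 1 |
| green | 5.00 | 28 | 28 | 0 |
| red | 0.417 | 30 | 16 | 6 |
| red | 0.667 | 30 | 23 | 2 |
| red | 1.33 | 33 | 28 | 1 |
| red | 2.50 | 30 | 30 | 1 |
| red | 5.00 | 30 | 29 | 0 |

(standard deviation of a reading: 1.5 percentage points)

- free catalyst is single-handed; left-handed substrate and right-handed substrate are mirror images of each other, charged as a racemate, each of them at the stated concentration
- an excess is the difference of the two amounts in percent of their sum
- an excess is below zero if the other one leads

- excess of left-handed product over right-handed product in the product at 20 min
- excess of left-handed product over right-handed product in the product at 6.0 h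
- part of the left-handed substrate and right-handed substrate charged together that has reacted at 6.0 h

In the red run, left-handed product minus right-handed product falls from 14 percentage points to 7 points. So it loses 1.20 /h: this is the decade rate D of racemization, the decades lost per hour by that difference. It is a loose reading, with 1.5 points of scatter on each amount.

For the new flask, 20 min is 0.401 decades. Two extreme flasks make pure left-handed product, one at the start and one at the moment of sampling; evenly spread making lies between them.

| Left-handed product made | Excess at 20 min |
|---|---|
| at the start | 39.7% |
| evenly | 63.0% |
| at that moment | 100% |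

The flask's loading lies between green and red, whose left-handed substrate reads 10% at 1.00 h and 6% at 0.417 h. I therefore take making in the flask as front-loaded and expect right-handed product to lower the excess further, so I put ea between the first two rows. For eb, green's left-handed substrate reads 0% at 3.00 h; the 3.61 decades from then to 6.0 h make eb zero. For cb, the runs end at 56.0% and 59.0%, and I expect the flask between them.

The forecast gives 42%, 0% and 58.5%, arguing that “the product ends up racemic, so the product racemizes”.

The flask gives 45.0%, 0% and 58.3%.

    reagent + free catalyst → spent catalyst B (k = 2.80 × 10⁻⁴ /M/s)
    free catalyst + right-handed substrate ⇌ catalyst intermediate B (K = 0.890 /M, k = 0.0770 /M/s)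
    free catalyst + left-handed substrate ⇌ catalyst intermediate A (K = 19.0 /M, k = 0.0460 /M/s)
    left-handed product ⇌ right-handed product (k = 3.90 × 10⁻⁴ /s)
    reagent + catalyst intermediate B → free catalyst + right-handed product (k = 0.00360 /M/s)
    free catalyst → spent catalyst A (k = 3.40 × 10⁻⁴ /s)
    reagent + catalyst intermediate A → free catalyst + left-handed product (k = 0.0140 /M/s)

The flask's 45.0% lies above 39.7% and below 63.0%, and its forward half-life of left-handed product into right-handed product, 0.49 h, is short against 6.0 h. From 1.33 h, where the red run reads 1% left-handed substrate, to 6.0 h is 5.60 decades by D, and the neighbour flask with 17 mol% of free catalyst stands at an excess of 0% at 6.0 h.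

The data are simulated for substances that don't exist.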